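## Retrosynthetic overview

1. The last step frees the C7 phenol from a triisopropylsilyl ether. The geranyl ether on ring B is carried from the start (geranyl = (2E)-3,7-dimethylocta-2,6-dien-1-yl).
2. Ring C (the pyranone) is cut at C2–C3 and C4–C4a. It is made by a stepwise cationic [4+2] annulation of an O-aryl oxocarbenium ion (C4a=C8a–O1=C2, cationic at C2) with ethoxyacetylene as a ketene equivalent (C3–C4). A chiral counteranion sets C2, and the enol ether formed is hydrolysed to the C4 ketone in the same flask.
3. Enabling feature: the ether oxygen O1 sits between the benzylic carbon C2, which carries the electron-rich 4-geranyloxyphenyl ring B and can bear a cation, and the resorcinol-type ring A, whose C4a is ortho to O1 and para to the C7 oxygen.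
4. The cation precursor is an O-aryl O-acetyl acetal, made by reductive acetylation of the aryl ester from 4-(geranyloxy)benzoic acid and mono-silylated resorcinol.
5. Ring order: rings A and B are bought (resorcinol, methyl 4-hydroxybenzoate); ring C is the only ring formed, in step 6.

Key step: step 6

Assumption: the sense of induction of the chiral acid in step 6 cannot be foretold with certainty, so the enantiomer of the acid [the imidodiphosphorimidate (ArO)2P(=NTf)–NH–P(=NTf)(OAr)2, each (ArO)2 being the same atropisomer of 3,3'-bis[3,5-bis(trifluoromethyl)phenyl]-1,1'-binaphthalene-2,2'-diolate, Tf = CF3SO2] that leads to 2S is to be assigned by a test run.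

## Route

Step 1
Reactants: 1 resorcinol
Product: 2 3-(triisopropylsilyloxy)phenol
Conditions: iPr3SiCl (1 equiv), 1 (3 equiv), imidazole, DMF, 0 °C to rt
Reagents that add atoms: chlorotriisopropylsilane, CC(C)[Si](Cl)(C(C)C)C(C)C
Why: Imidazole-promoted O-silylation of a symmetric diol, in which the threefold excess of resorcinol should bias the statistical outcome to the mono-ether and is washed out with water afterwards.

Step 2
Reactants: 3 methyl 4-hydroxybenzoate; 4 geranyl bromide [(2E)-1-bromo-3,7-dimethylocta-2,6-diene]
Product: 5 methyl 4-(geranyloxy)benzoate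
Conditions: K2CO3, acetone, reflux
Reagents that add atoms: none
Why: Williamson ether synthesis, in which the phenoxide should displace the primary allylic bromide directly, so that the (E)-alkene geometry of the geranyl unit is kept.

Step 3
Reactants: 5 methyl 4-(geranyloxy)benzoate
Product: 6 4-(geranyloxy)benzoic acid
Conditions: LiOH, THF/MeOH/H2O, 40 °C; then aq. HCl to pH 3, 0 °C
Reagents that add atoms: lithium hydroxide, [Li+].[OH-]
Why: Ester saponification by acyl–oxygen cleavage, to which the allylic aryl ether and the two trisubstituted alkenes are inert, followed by brief cold acidification.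

Step 4
Reactants: 6 4-(geranyloxy)benzoic acid; 2 3-(triisopropylsilyloxy)phenol
Product: 7 3-(triisopropylsilyloxy)phenyl 4-(geranyloxy)benzoate
Conditions: N,N'-dicyclohexylcarbodiimide, DMAP (cat.), CH2Cl2, 0 °C to rt
Reagents that add atoms: none
Why: Steglich esterification, in which DMAP carries the acyl group from the O-acylisourea to the weakly nucleophilic phenol under neutral conditions that leave the silyl and geranyl ethers untouched.

Step 5
Reactants: 7 3-(triisopropylsilyloxy)phenyl 4-(geranyloxy)benzoate
Product: 9 [4-(geranyloxy)phenyl][3-(triisopropylsilyloxy)phenoxy]methyl acetate (racemic), via aluminium hemiacetal 8 (not isolated)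
Conditions: iBu2AlH, CH2Cl2, −78 °C; then pyridine, DMAP, Ac2O, −78 to −20 °C
Reagents that add atoms: acetic anhydride, CC(=O)OC(C)=O
Why: Reductive acetylation of an ester, in which iBu2AlH should add once at −78 °C to give the tetrahedral aluminium hemiacetal 8, which is O-acetylated in place before it can collapse; the acetal carbon forms racemic, which is harmless because step 6 makes it planar.

Step 6
Reactants: 9 [4-(geranyloxy)phenyl][3-(triisopropylsilyloxy)phenoxy]methyl acetate; 10 ethoxyacetylene
Product: 14 (2S)-2-[4-(geranyloxy)phenyl]-7-(triisopropylsilyloxy)-2,3-dihydro-4H-chromen-4-one, via oxocarbenium ion 11 (not isolated), via ketenium ion 12 (not isolated), via enol ether 13 (not isolated)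
Conditions: imidodiphosphorimidate acid (5 mol %, enantiomer matched to the required 2S configuration), 10 (3 equiv, slow addition), CH2Cl2/toluene, −78 °C; then aq. HCl (1 mol/L), THF, 0 °C
Reagents that add atoms: water, O
Why: Proposed new method: the chiral acid should ionise the acetate of 9 (the only group able to leave, because an acyloxy group cannot stabilise the cation that loss of the aryloxy group would give) to the O-aryl oxocarbenium ion 11 paired with the confined chiral anion, the terminal carbon of ynol ether 10 should add to its benzylic carbon (new bond C2–C3), and the ketenium ion 12 so formed should be caught at once by ring A at the carbon ortho to the ether oxygen and para to the silyloxy group (new bond C4–C4a), after which loss of a proton returns the acid and leaves enol ether 13, hydrolysed in the same flask to ketone 14. The closest known reaction types are the Lewis acid-promoted oxa-Povarov reaction of O-aryl oxocarbenium ions with alkenes, the Povarov-type annulation of N-aryl iminium ions with ynamides, the Friedel–Crafts closure of ketenium ions made from ynol ethers, and counteranion-directed additions to oxocarbenium ions under confined chiral acid or anion-binding catalysis; what is new is their union on an O-aryl cation with an ynol ether as ketene equivalent under enantiocontrol. Ring C closes by a 6-exo-dig Friedel–Crafts attack of the arene on the sp carbon of the ketenium ion, so that overall a stepwise cationic formal [4+2] annulation of the 2-oxadiene cation C4a=C8a–O1=C2 with the alkyne results. The only new stereocenter, C2, is set in the first carbon–carbon bond formation by the chiral anion, which should shield one face of the planar cation in the contact ion pair, and nothing later touches this center. The step needs the ynol ether to win as nucleophile over the geranyl alkenes and over ring A of a second molecule (it is far more nucleophilic than either at −78 °C), needs attack of the arene carbon to win over attack of the ether oxygen, which would lead to an aryl cinnamate by formal metathesis (secured by the doubly activated C4a and the poor donor power of an aryl ether oxygen), and needs closure at C4a and not at the carbon between the two oxygens (secured by the bulky triisopropylsilyl group).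

Step 7
Reactants: 14 (2S)-2-[4-(geranyloxy)phenyl]-7-(triisopropylsilyloxy)-2,3-dihydro-4H-chromen-4-one
Product: 15 (2S)-2-[4-(geranyloxy)phenyl]-7-hydroxy-2,3-dihydro-4H-chromen-4-one (CNP0302343.1)
Conditions: Bu4NF, AcOH (1:1), THF, 0 °C
Reagents that add atoms: none
Why: Fluoride-mediated cleavage of the aryl silyl ether, in which the acetic acid buffer protonates the phenoxide as it forms, so that base-induced ring opening of the flavanone and with it loss of the C2 configuration should be avoided, while the geranyl ether is inert.

## Compound list

1 | resorcinol | Oc1cccc(O)c1 | starting material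
2 | 3-(triisopropylsilyloxy)phenol | CC(C)[Si](Oc1cccc(O)c1)(C(C)C)C(C)C | intermediate
3 | methyl 4-hydroxybenzoate | COC(=O)c1ccc(O)cc1 | starting material
4 | geranyl bromide, (2E)-1-bromo-3,7-dimethylocta-2,6-diene | CC(C)=CCC/C(C)=C/CBr | starting material
5 | methyl 4-(geranyloxy)benzoate | CC(C)=CCC/C(C)=C/COc1ccc(C(=O)OC)cc1 | intermediate
6 | 4-(geranyloxy)benzoic acid | CC(C)=CCC/C(C)=C/COc1ccc(C(=O)O)cc1 | intermediate
7 | 3-(triisopropylsilyloxy)phenyl 4-(geranyloxy)benzoate | CC(C)=CCC/C(C)=C/COc1ccc(C(=O)Oc2cccc(O[Si](C(C)C)(C(C)C)C(C)C)c2)cc1 | intermediate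
8 | diisobutylaluminium alkoxide of the O-aryl hemiacetal of 7 (racemic) | CC(C)=CCC/C(C)=C/COc1ccc(C(O[Al](CC(C)C)CC(C)C)Oc2cccc(O[Si](C(C)C)(C(C)C)C(C)C)c2)cc1 | intermediate (not isolated)
9 | [4-(geranyloxy)phenyl][3-(triisopropylsilyloxy)phenoxy]methyl acetate (racemic) | CC(C)=CCC/C(C)=C/COc1ccc(C(OC(C)=O)Oc2cccc(O[Si](C(C)C)(C(C)C)C(C)C)c2)cc1 | intermediate
10 | ethoxyacetylene (ethoxyethyne) | C#COCC | starting material
11 | [4-(geranyloxy)benzylidene][3-(triisopropylsilyloxy)phenyl]oxonium ion, ion pair with the chiral anion | CC(C)=CCC/C(C)=C/COc1ccc(C=[O+]c2cccc(O[Si](C(C)C)(C(C)C)C(C)C)c2)cc1 | intermediate (not isolated)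
12 | (S)-configured O-ethyl ketenium ion, the adduct of 10 at the benzylic carbon of 11 | CC(C)=CCC/C(C)=C/COc1ccc([C@H](C=C=[O+]CC)Oc2cccc(O[Si](C(C)C)(C(C)C)C(C)C)c2)cc1 | intermediate (not isolated)
13 | (2S)-4-ethoxy-2-[4-(geranyloxy)phenyl]-7-(triisopropylsilyloxy)-2H-chromene | CC(C)=CCC/C(C)=C/COc1ccc([C@@H]2C=C(OCC)c3ccc(O[Si](C(C)C)(C(C)C)C(C)C)cc3O2)cc1 | intermediate (not isolated)
14 | (2S)-2-[4-(geranyloxy)phenyl]-7-(triisopropylsilyloxy)-2,3-dihydro-4H-chromen-4-one | CC(C)=CCC/C(C)=C/COc1ccc([C@@H]2CC(=O)c3ccc(O[Si](C(C)C)(C(C)C)C(C)C)cc3O2)cc1 | intermediate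
15 | (2S)-2-[4-(geranyloxy)phenyl]-7-hydroxy-2,3-dihydro-4H-chromen-4-one | CC(C)=CCC/C(C)=C/COc1ccc([C@@H]2CC(=O)c3ccc(O)cc3O2)cc1 | target

## Step count and risks

Total step count: 7. Longest linear sequence: 6 steps (3 to 5 to 6 to 7 to 9 to 14 to 15; step 1 feeds in at step 4).

Steps most likely to fail:

1. Step 6. The ion pair may discriminate the two faces of the cation poorly. The ketenium ion may also be diverted by attack of the ether oxygen, or the ynol ether may be protonated before the carbon–carbon bond forms. The fallback uses known chemistry, sets out from 4 and comes back at 14. Compound 4 alkylates commercial 4-(4,4,5,5-tetramethyl-1,3,2-dioxaborolan-2-yl)phenol (K2CO3, acetone) to give 2-[4-(geranyloxy)phenyl]-4,4,5,5-tetramethyl-1,3,2-dioxaborolane F1. Commercial 7-hydroxy-4H-chromen-4-one is silylated (iPr3SiCl, imidazole, DMF) to 7-(triisopropylsilyloxy)-4H-chromen-4-one F2. A rhodium-catalysed asymmetric 1,4-addition of F1 to F2 ([Rh(OH)(cod)]2, a chiral bisphosphine of the MeO-BIPHEP type in the antipode that gives 2S, dioxane/water) should then deliver 14, with the aryl group carried to C2 on the face fixed by the ligand.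

2. Step 5. The aluminium hemiacetal may collapse with loss of the aryloxide before it is acetylated, which would lead to over-reduction. The fallback sets out from 4 and comes back at 9. Compound 4 alkylates commercial 4-hydroxybenzaldehyde (K2CO3, DMF) to give 4-(geranyloxy)benzaldehyde F3. Acetyl chloride with catalytic ZnCl2 (CH2Cl2, 0 °C) should add across the carbonyl group to give chloro[4-(geranyloxy)phenyl]methyl acetate F4. Displacement of the chloride by phenol 2 (Cs2CO3, MeCN, 0 °C) should then give 9.

3. Step 7. The phenoxide or fluoride may act as a base and open ring C by β-elimination of the aryloxide, which would erode the C2 configuration. The fallback sets out from 13 and comes back at 15. The annulation mixture of step 6 is quenched with Et3N instead of aqueous acid, and enol ether 13 is desilylated with Bu4NF (THF, 0 °C) to give (2S)-4-ethoxy-2-[4-(geranyloxy)phenyl]-2H-chromen-7-ol F5. This compound has no ketone, so ring opening by β-elimination cannot take place. Hydrolysis of the enol ether with aqueous oxalic acid in THF at 0 °C should then give 15.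

Further compounds
F1 | step 6 | 2-[4-(geranyloxy)phenyl]-4,4,5,5-tetramethyl-1,3,2-dioxaborolane | CC(C)=CCC/C(C)=C/COc1ccc(B2OC(C)(C)C(C)(C)O2)cc1
F2 | step 6 | 7-(triisopropylsilyloxy)-4H-chromen-4-one | O=c1ccoc2cc(O[Si](C(C)C)(C(C)C)C(C)C)ccc12
F3 | step 5 | 4-(geranyloxy)benzaldehyde | CC(C)=CCC/C(C)=C/COc1ccc(C=O)cc1
F4 | step 5 | chloro[4-(geranyloxy)phenyl]methyl acetate (racemic) | CC(C)=CCC/C(C)=C/COc1ccc(C(Cl)OC(C)=O)cc1
F5 | step 7 | (2S)-4-ethoxy-2-[4-(geranyloxy)phenyl]-2H-chromen-7-ol | CC(C)=CCC/C(C)=C/COc1ccc([C@@H]2C=C(OCC)c3ccc(O)cc3O2)cc1
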